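Remark on the chemistry: positions are numbered as in the lactone, C1 being the carbonyl carbon and C26 the methylene on the ring oxygen. The target is achiral and has no double bond, so no stereodescriptor applies to any compound of the route.

Numbering used throughout: 1 octadecanedioic acid mono-tert-butyl ester; 2 10-hydroxydecanoic acid; 3 tert-butyl 26-hydroxyhexacosanoate; 4 26-(trifluoroacetoxy)hexacosanoic acid; 5 26-hydroxyhexacosanoic acid; 6 mixed anhydride of 5 with 2,4,6-trichlorobenzoic acid; 7 26-hexacosanolide.

## Analysis of the target

26-Hexacosanolide (7) is a monocyclic 27-membered lactone: 26 carbons and one oxygen in the ring, C1 as the ester carbonyl, and C2 to C26 as an unbroken run of 25 methylenes. There is no stereocentre, no double bond and no branch, so nothing has to be controlled stereochemically, and the only reactive group is the lactone, which is open to hydroxide, alkoxides and transesterification catalysts and is therefore made last. The difficulty lies elsewhere: a C26 chain with two different termini must be assembled with an exact carbon count, because ring homologues differing by one or two methylenes are waxes of the same polarity and could not be removed; the ring is strain-free but entropically costly, so closure competes with oligomerisation; and every intermediate is a poorly soluble wax without a chromophore. Between C2 and C25 the chain offers no functional handle, so any internal C–C bond made by polar chemistry would leave a group (olefin, alkyne, sulfone, carbonyl) that must be erased afterwards. The strategy rests on the C17–C18 bond, a bond between two ordinary methylenes. Both carbons can be generated as primary radicals by loss of a carboxyl group: C17 from the 18-carbon half-ester 1, which supplies C1–C17 with C1 already at the acid oxidation level, and C18 from the 10-carbon hydroxy acid 2, which supplies C18–C26 with the C26 oxygen in place. One bond formation therefore delivers the whole saturated seco skeleton with both ends differentiated.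

## Retrosynthetic reasoning

**7 to 5.** The ring contains a single heteroatom bond, the acyl–oxygen bond between C1 and the oxygen on C26, and it is cut first. Every other ring bond is an unactivated C–C bond, whose formation in a ring-closing sense would need two extra functional groups and their later removal. Opening the lactone gives the linear hydroxy acid 5, with both ends at the correct oxidation level. In the forward direction the carboxyl group of 5 must be activated in the presence of its own hydroxyl group and captured intramolecularly. This is planned through the mixed anhydride 6 under high dilution; because a 27-membered lactone has no ring strain, dilution alone decides between closure and oligomerisation.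

**5 to 3.** No skeletal bond is cut here; the C1 carboxyl group is traced back to its tert-butyl ester 3. The mask is needed because the chain-building step consumes free carboxyl groups, so the one that is to survive as C1 must not be a carboxylate at that stage. A tert-butyl ester is chosen because it does not exchange with an alcoholic solvent and is removed without touching the chain. The forward step is an acidolysis. A strong carboxylic acid that removes the tert-butyl group will also acylate the free C26 hydroxyl, so the step is planned to pass through the O-acyl acid 4, and a basic hydrolysis before isolation releases 5 from it.

**3 to 1 and 2.** The C17–C18 bond is cut homolytically, each carbon taking one electron and, in the retrosynthetic sense, a carboxyl group. All 24 methylene–methylene bonds of 3 are electronically alike, so the choice of this one is dictated by supply: one extra carboxyl carbon on the C1–C17 piece gives the 18-carbon diacid half-ester 1, and one on the C18–C26 piece gives the ω-hydroxy acid 2, both stock chemicals. The gain is the complete carbon skeleton in one operation, with no residual functionality at the junction and with C1 and C26 already differentiated. The forward reaction must generate both primary radicals at the same anode and have them combine with each other rather than each with its own kind, without touching the ester or the hydroxyl group. Cross-coupling is favoured by an excess of 2, and purification relies on the different number of hydroxyl groups in the three coupling products.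

Compounds 1 and 2 are purchased, so no further disconnection is needed.

## Alternatives that were turned down

**Alternative 1:** Two ring bonds, C9–C10 and C19–C20, are cut as the olefins of hexacosa-9,19-dien-26-olide (A3). This divides the ring into the commercial 17-membered musk lactone isoambrettolide (A1; it supplies C1–C9 and C20–C26 with the ester in place) and cis-cyclodecene (A2; C10–C19).
- Forward key step: the second-generation Grubbs catalyst RuCl2(=CHPh)(PCy3)(H2IMes) opens A2 and stitches its ten carbons into the olefin of A1 by ring-opening/ring-closing cross-metathesis at high dilution. Hydrogenation of A3 over Pd/C would finish.
- For: two steps, no protecting group, no lactonisation because the ester is never opened, and no atom lost. On step and atom economy this is stronger than the chosen route.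
- Against: nothing in A1 or A2 distinguishes a single insertion from none, two or three, or from self-metathesis of A1 to its cyclic dimer. All of these interconvert on the same catalyst, so A3 would be one member of an equilibrium population whose share is set by ring–chain thermodynamics, not by design.
- Against, more serious: hydride species formed by decomposition of RuCl2(=CHPh)(PCy3)(H2IMes) migrate double bonds, and metathesis of a migrated olefin removes or adds single methylene units. After hydrogenation these become 25- and 27-carbon lactones that cannot be separated from 7.
- Comparison: the chosen route fixes the carbon count through 1 and 2, involves no equilibration, and gives by-products that differ from 3 in functional-group count rather than ring size. The price is one more step and a separate high-dilution closure.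

**Alternative 2:** The C11–C12 bond is cut after introducing a conjugated diyne, giving hexacosa-10,12-diyn-26-olide (A5). Its open precursor is the ester pentadec-14-yn-1-yl undec-10-ynoate (A4), which is assembled from pentadec-14-yn-1-ol (A6) and undec-10-ynoic acid (A7).
- Forward key step: Eglinton oxidative coupling of the two terminal alkynes of A4 with stoichiometric Cu(OAc)2 in pyridine at high dilution closes the ring. Exhaustive hydrogenation of A5 over Pd/C follows.
- For: A4 is made early by a trivial intermolecular esterification of A7 with A6. The ring is closed by C–C bond formation between two identical, reactive termini, so there is no cross-/self-coupling ambiguity within the molecule, and the chain length is defined. On selectivity of the C–C bond formation this is stronger than a statistical radical coupling.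
- Against: A7 is a catalogue acid, but A6 is not a stock chemical and would need a multistep chain extension and alkyne isomerisation, so the route runs to roughly twice the length. The closure still needs high dilution, with intermolecular coupling to cyclic dimers as the competing path, so the entropic problem is moved rather than removed. A large excess of Cu(OAc)2 is required, and four π bonds must be hydrogenated.
- Comparison: the chosen route is about half as long, uses two catalogue acids, and creates the saturated chain directly.

**Alternative 3:** The C13–C14 bond is cut as the olefin of hexacos-13-en-26-olide (A9), leading back to erucyl erucate (A8), the wax ester whose acyl and alkyl halves each carry a Z-olefin thirteen carbons from the ester function.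
- Forward key step: ring-closing metathesis of A8 with the second-generation Grubbs catalyst RuCl2(=CHPh)(PCy3)(H2IMes) at high dilution joins the two olefins into the 27-membered ring and expels the two nine-carbon tails as octadec-9-ene (A10). Hydrogenation of A9 over Pd/C follows.
- For: A8 is a bulk material, the ester is in place, and ring closure coincides with C–C bond formation. With two steps this is shorter and cheaper than the chosen route.
- Against: 18 of the 44 carbons of A8 are discarded as A10. A10 is not volatile and stays in solution as a competent metathesis partner, so closure is driven by dilution only.
- Against: olefin migration before metathesis again leads to ring homologues.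
- Against: A8 of natural origin carries homologous chains two carbons shorter and longer, with the olefin eleven or fifteen carbons from the ester group. These would give rings two carbons smaller or larger, again inseparable after hydrogenation.
- Comparison: the chosen route offers a chain that is saturated from the start (no hydrogenation, no isomerisation channel), a carbon count fixed by 1 and 2, bond formation by electrons alone, and by-products that differ from 3 in polarity class.

Key step: step 1

## Route

Step 1
Reactants: 1 octadecanedioic acid mono-tert-butyl ester (18-tert-butoxy-18-oxooctadecanoic acid), 1 equiv; 2 10-hydroxydecanoic acid, 4 equiv
Product: 3 tert-butyl 26-hydroxyhexacosanoate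
Conditions: KOH (0.1 equiv per CO2H), MeOH, smooth Pt anode, Pt cathode, undivided cell, constant current ca. 0.25 A cm−2, 45–50 °C, until the electrolyte turns faintly alkaline
Reagents that add atoms: none
Why: Crossed Kolbe electrolysis of a half-ester with a second alkanoic acid, a long-established anodic chain-building reaction: each carboxylate is discharged at the Pt anode to an acyloxy radical that loses CO2 at once, leaving the primary radicals tBuO2C(CH2)16· (C1–C17) and HO(CH2)9· (C18–C26) side by side in the reaction layer. High current density, a largely un-neutralised acid and methanol as solvent keep the radical concentration high, so that bimolecular recombination to the C17–C18 bond outruns a second electron transfer; unbranched primary radicals without an α-heteroatom are in any case reluctant to be oxidised to cations. No ring is closed and no stereocentre is formed, so the only selectivity required is cross- over self-coupling. That selectivity is statistical (self-coupled 1 : 3 : self-coupled 2 expected as 1 : 2n : n² for n equivalents of 2 at equal discharge rates), which is why the inexpensive acid 2 is taken in fourfold excess. Chemoselectivity is secured by the substrate: the tert-butyl ester is not a carboxylate and does not exchange in weakly acidic methanol, and the remote primary hydroxyl is no easier to oxidise than the solvent, which is itself left alone in the Kolbe regime. The three coupled products carry two, one and no hydroxyl group, so 3 should be separable from the symmetrical C18 diol and the symmetrical C34 diester by chromatography on silica or by fractional crystallisation. Because radical recombination neither adds nor removes methylene units, the chain length of 3 is fixed by the carbon counts of 1 and 2.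

Step 2
Reactants: 3 tert-butyl 26-hydroxyhexacosanoate
Product: 5 26-hydroxyhexacosanoic acid, via 26-(trifluoroacetoxy)hexacosanoic acid 4 (not isolated)
Conditions: CF3CO2H/CH2Cl2 (1:1), rt; evaporate; then KOH, THF/MeOH/H2O, 50 °C; then aq. HCl to pH 2
Reagents that add atoms: none
Why: Acidolysis of a tert-butyl ester: protonation and alkyl–oxygen fission release the tert-butyl cation, which leaves as 2-methylpropene, and both carboxyl oxygens stay on C1. In this medium the primary C26 hydroxyl is expected to be esterified to the trifluoroacetate 4 (and some intermolecular ester may form on concentration), so the crude acid is saponified; the labile trifluoroacetate and any oligoester links are cleaved at the acyl carbon, and acidification should precipitate 5 as a filterable solid.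

Step 3
Reactants: 5 26-hydroxyhexacosanoic acid
Product: 7 26-hexacosanolide (oxacycloheptacosan-2-one), via 26-hydroxyhexacosanoic 2,4,6-trichlorobenzoic anhydride 6 (not isolated)
Conditions: 2,4,6-Cl3C6H2COCl, Et3N, THF, rt to 40 °C; then syringe-pump addition to DMAP, toluene, reflux (final ca. 1 mM)
Reagents that add atoms: none
Why: Yamaguchi macrolactonisation: the aroyl carbonyl of mixed anhydride 6 is shielded by its two ortho chlorines, so DMAP attacks the aliphatic C1 carbonyl and the resulting acylpyridinium is captured by the C26 hydroxyl. The 27-membered ring has no angle or transannular strain, so slow addition into hot dilute toluene should be enough to favour closure over intermolecular acylation; no stereocentre is involved.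

## Compound list

1 | octadecanedioic acid mono-tert-butyl ester (18-tert-butoxy-18-oxooctadecanoic acid) | CC(C)(C)OC(=O)CCCCCCCCCCCCCCCCC(=O)O | starting material
2 | 10-hydroxydecanoic acid | OCCCCCCCCCC(=O)O | starting material
3 | tert-butyl 26-hydroxyhexacosanoate | CC(C)(C)OC(=O)CCCCCCCCCCCCCCCCCCCCCCCCCO | intermediate
4 | 26-(trifluoroacetoxy)hexacosanoic acid | OC(=O)CCCCCCCCCCCCCCCCCCCCCCCCCOC(=O)C(F)(F)F | intermediate (not isolated)
5 | 26-hydroxyhexacosanoic acid | OC(=O)CCCCCCCCCCCCCCCCCCCCCCCCCO | intermediate
6 | 26-hydroxyhexacosanoic 2,4,6-trichlorobenzoic anhydride | O=C(OC(=O)c1c(Cl)cc(Cl)cc1Cl)CCCCCCCCCCCCCCCCCCCCCCCCCO | intermediate (not isolated)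
7 | 26-hexacosanolide (oxacycloheptacosan-2-one) | O=C1CCCCCCCCCCCCCCCCCCCCCCCCCO1 | target

## Step count and least certain steps

Total step count: 3. Longest linear sequence: 3 steps (1 or 2 to 3 to 5 to 7).

**Step 1 (key step).**
- What may go wrong: loss of cross-selectivity and of the radical pathway. If the two carboxylates discharge at unequal rates, self-coupling of each acid gains at the expense of 3.
- The waxy coupling products may also deposit on the anode, so that the effective current density collapses and two-electron (Hofer–Moest) oxidation to methyl ethers and olefins, together with radical disproportionation, takes over.
- Within the method, an inert hydrocarbon upper phase or a pyridine co-solvent and periodic reversal of polarity would be tried first.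
- Fallback: the statistical radical–radical coupling is replaced by a catalyst-controlled decarboxylative cross-coupling at the same C17–C18 bond; it sets out from 1 and comes back to the route at 3. Acid 1 is esterified with N-hydroxyphthalimide (N,N'-diisopropylcarbodiimide, cat. DMAP, CH2Cl2) to the redox-active ester 1-tert-butyl 18-(1,3-dioxoisoindolin-2-yl) octadecanedioate F1. Separately, 9-bromononan-1-ol F2 is silylated (tert-butyldimethylsilyl chloride, imidazole, DMF) to ((9-bromononyl)oxy)(tert-butyl)dimethylsilane F3, which is converted with Mg in THF into [9-(tert-butyldimethylsilyloxy)nonyl]magnesium bromide F4 and then transmetallated with ZnCl2 (0.5 equiv) to bis[9-(tert-butyldimethylsilyloxy)nonyl]zinc F5. Decarboxylative Negishi alkyl–alkyl coupling of F1 with F5 (NiCl2(dme), 4,4'-di-tert-butyl-2,2'-bipyridine, THF/DMF, rt) should give tert-butyl 26-(tert-butyldimethylsilyloxy)hexacosanoate F6, and Bu4NF in THF removes the silyl group and returns the route to 3. This costs four more operations, but each gives one defined product.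

**Step 3.**
- What may go wrong: intermolecular acyl transfer outrunning ring closure. The effective molarity of a 27-membered ring is low, and the poor solubility of 5 could let it enter the hot solution as aggregates, giving the cyclic dimer and linear oligoesters.
- In addition, aroylation of the free C26 hydroxyl during anhydride formation would cap the chain.
- Fallback: from 5 directly to 7 by Mitsunobu macrolactonisation (PPh3, diisopropyl azodicarboxylate, toluene/THF, slow addition, high dilution). The polarity of the closure is inverted: the unhindered primary C26 hydroxyl is activated as its alkoxyphosphonium ion and the C1 carboxylate displaces it. No acylating agent is present, so the alcohol cannot be capped. No new isolable compound is made.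

**Step 2.**
- What may go wrong: incomplete unmasking of the hydroxyl group and self-esterification of the hydroxy acid while the strongly acidic solution is concentrated.
- Gelation of the long-chain carboxylate formed with KOH during saponification would also make acidification and isolation lossy.
- Fallback: the hydroxyl group is taken out of play before the acid step and the ring is closed by O-alkylation; the sequence sets out from 3 and comes back to the route at 7, bypassing 5 and step 3. Appel bromination of 3 (CBr4, PPh3, CH2Cl2, 0 °C) gives tert-butyl 26-bromohexacosanoate F7, and CF3CO2H/CH2Cl2 then cleaves the ester to 26-bromohexacosanoic acid F8; no hydroxyl is left to be acylated and no base treatment is needed. Slow addition of F8 to Cs2CO3 in DMF at 70–80 °C lets the carboxylate displace bromide at C26 and close the ring to 7. The sequence from 3 is one operation longer than steps 2 and 3.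

## Further compounds

F1 | step 1 | 1-tert-butyl 18-(1,3-dioxoisoindolin-2-yl) octadecanedioate | CC(C)(C)OC(=O)CCCCCCCCCCCCCCCCC(=O)ON1C(=O)c2ccccc2C1=O
F2 | step 1 | 9-bromononan-1-ol | OCCCCCCCCCBr
F3 | step 1 | ((9-bromononyl)oxy)(tert-butyl)dimethylsilane | CC(C)(C)[Si](C)(C)OCCCCCCCCCBr
F4 | step 1 | [9-(tert-butyldimethylsilyloxy)nonyl]magnesium bromide | CC(C)(C)[Si](C)(C)OCCCCCCCCC[Mg]Br
F5 | step 1 | bis[9-(tert-butyldimethylsilyloxy)nonyl]zinc | CC(C)(C)[Si](C)(C)OCCCCCCCCC[Zn]CCCCCCCCCO[Si](C)(C)C(C)(C)C
F6 | step 1 | tert-butyl 26-(tert-butyldimethylsilyloxy)hexacosanoate | CC(C)(C)OC(=O)CCCCCCCCCCCCCCCCCCCCCCCCCO[Si](C)(C)C(C)(C)C
F7 | step 2 | tert-butyl 26-bromohexacosanoate | CC(C)(C)OC(=O)CCCCCCCCCCCCCCCCCCCCCCCCCBr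
F8 | step 2 | 26-bromohexacosanoic acid | OC(=O)CCCCCCCCCCCCCCCCCCCCCCCCCBr
F0 | step 3 | none | none
A1 | alternative 1 | isoambrettolide (hexadec-9-en-16-olide; E/Z mixture, drawn E) | O=C1CCCCCCC/C=C/CCCCCCO1
A2 | alternative 1 | cis-cyclodecene | C1CCCC/C=C\CCC1
A3 | alternative 1 | hexacosa-9,19-dien-26-olide (E/Z mixture, drawn E,E) | O=C1CCCCCCC/C=C/CCCCCCCC/C=C/CCCCCCO1
A4 | alternative 2 | pentadec-14-yn-1-yl undec-10-ynoate | C#CCCCCCCCCC(=O)OCCCCCCCCCCCCCC#C
A5 | alternative 2 | hexacosa-10,12-diyn-26-olide | O=C1CCCCCCCCC#CC#CCCCCCCCCCCCCCO1
A6 | alternative 2 | pentadec-14-yn-1-ol | OCCCCCCCCCCCCCC#C
A7 | alternative 2 | undec-10-ynoic acid | OC(=O)CCCCCCCCC#C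
A8 | alternative 3 | erucyl erucate ((Z)-docos-13-en-1-yl (Z)-docos-13-enoate) | CCCCCCCC/C=C\CCCCCCCCCCCC(=O)OCCCCCCCCCCCC/C=C\CCCCCCCC
A9 | alternative 3 | hexacos-13-en-26-olide (E/Z mixture, drawn E) | O=C1CCCCCCCCCCC/C=C/CCCCCCCCCCCCO1
A10 | alternative 3 | octadec-9-ene (E/Z mixture, drawn E) | CCCCCCCC/C=C/CCCCCCCC
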